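**Plan**

1. Retrosynthesis: take off the two tiglates and the epoxide (back to a C-6/C-7 alkene with ketones at C-4 and C-8), then cut the seven-membered ring at C-5–C-6 and at C-3a–C-8a in one intramolecular (4+3) cycloaddition.
2. Enabling feature: oxygenated C-4 sits between C-5 (CH2) and C-3a (CH), a 2-oxyallyl unit, and C-3a carries the tertiary C-3 carbinol, which is what a C-3a/C-3 oxirane leaves behind when it ionises. C-6–C-7–C-8–C-8a is a diene and C-1–C-2–C-3 of the cyclopentane is a three-atom tether.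
3. Forward: a linear chain is built (Wittig, asymmetric propargylation, ynoate carbocupration, Sharpless epoxidation, methyl ketone, enol silane). Et3SiOTf then closes the five- and seven-membered rings together and creates C-3a and the quaternary C-8a.
4. Endgame: directed reduction at C-4, ene/transposition to the C-8 enone with tigloylation at C-4, Luche reduction, hydroxyl-directed epoxidation, second tigloylation, desilylation.
5. Stereochemistry: C-1 from the chiral phosphoric acid; C-3 (and C-3a, by inversion) from the Sharpless epoxide; C-8a from the compact cycloaddition transition state; C-4 from C-3–OH-directed hydride delivery; C-8 from convex-face hydride attack; C-6/C-7 from the C-8 hydroxyl.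

Key step: step 12

Remark: both esters are read as (E)-2-methylbut-2-enoates (tiglates). The core is numbered as azulene: C-1 CHOH, C-3 C(OH)(i-Pr), C-3a ring-fusion CH, C-4 and C-8 ester carbons, C-6/C-7 epoxide, C-8a ring-fusion C–CH3.

**Route**

Step 1
Reactants: 1 (E)-but-2-enal (crotonaldehyde); 2 2-(triphenylphosphoranylidene)propanal
Product: 3 (2E,4E)-2-methylhexa-2,4-dienal
Conditions: toluene, 80 °C
Reagents that add atoms: none
Why: Wittig olefination with a stabilised α-methyl ylide should give the (2E)-trisubstituted enal selectively, and the (E)-crotyl double bond is carried through unchanged.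

Step 2
Reactants: 3 (2E,4E)-2-methylhexa-2,4-dienal; 4 allenylboronic acid pinacol ester
Product: 5 (4S,5E,7E)-5-methylnona-5,7-dien-1-yn-4-ol
Conditions: (S)-TRIP phosphoric acid (5 mol %), 4 Å MS, toluene, −20 °C; aq. NaHCO3 work-up
Reagents that add atoms: none
Why: Brønsted acid-catalysed propargylboration through a closed six-membered SE2′ transition state should give the homopropargylic alcohol, with C-4 set by catalyst-controlled addition to the Si face of the aldehyde (the catalyst antipode is the control element and is chosen for that face).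

Step 3
Reactants: 5 (4S,5E,7E)-5-methylnona-5,7-dien-1-yn-4-ol
Product: 6 tert-butyldimethyl{[(4S,5E,7E)-5-methylnona-5,7-dien-1-yn-4-yl]oxy}silane
Conditions: TBSCl, imidazole, DMF, 0 °C → rt
Reagents that add atoms: tert-butyldimethylsilyl chloride, CC(C)(C)[Si](C)(C)Cl
Why: Imidazole-promoted silylation of the secondary alcohol; the bulky silyl ether is a poor Lewis base, which matters in step 12, and no stereocentre is touched.

Step 4
Reactants: 6 the silyl ether of step 3
Product: 7 methyl (5S,6E,8E)-5-[(tert-butyldimethylsilyl)oxy]-6-methyldeca-6,8-dien-2-ynoate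
Conditions: n-BuLi, THF, −78 °C; then ClCO2Me, −78 → 0 °C
Reagents that add atoms: methyl chloroformate, COC(=O)Cl
Why: Deprotonation of the terminal alkyne and C-acylation of the lithium acetylide with the chloroformate should give the ynoate.

Step 5
Reactants: 7 the ynoate of step 4
Product: 8 methyl (2E,5S,6E,8E)-5-[(tert-butyldimethylsilyl)oxy]-6-methyl-3-(propan-2-yl)deca-2,6,8-trienoate
Conditions: i-PrMgCl (2.2 equiv), CuI (1.1 equiv), THF, −40 → −78 °C; then 7, −78 °C; MeOH then aq. NH4Cl at −78 °C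
Reagents that add atoms: isopropylmagnesium chloride, CC(C)[Mg]Cl
Why: Conjugate syn-carbocupration of the ynoate at −78 °C and protonation of the alkenylcopper with retention should give the (2E)-enoate, in which the ester is cis to CH2 and trans to the isopropyl group, the geometry the oxirane needs.

Step 6
Reactants: 8 the enoate of step 5
Product: 9 (2E,5S,6E,8E)-5-[(tert-butyldimethylsilyl)oxy]-6-methyl-3-(propan-2-yl)deca-2,6,8-trien-1-ol
Conditions: i-Bu2AlH (2.5 equiv), CH2Cl2, −78 °C; Rochelle salt work-up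
Reagents that add atoms: none
Why: 1,2-Reduction of the enoate by diisobutylaluminium hydride should give the allylic alcohol with the alkene geometry intact.

Step 7
Reactants: 9 the allylic alcohol of step 6
Product: 10 [(2R,3R)-3-{(2S,3E,5E)-2-[(tert-butyldimethylsilyl)oxy]-3-methylhepta-3,5-dien-1-yl}-3-(propan-2-yl)oxiran-2-yl]methanol
Conditions: Ti(OiPr)4 (10 mol %), D-(−)-diethyl tartrate (12 mol %), t-BuOOH, 4 Å MS, CH2Cl2, −20 °C
Reagents that add atoms: tert-butyl hydroperoxide, CC(C)(C)OO
Why: Sharpless asymmetric epoxidation acts only on the allylic alcohol (the silyloxy diene has no free hydroxyl) and, with the D-(−)-tartrate, should deliver oxygen to the face that gives the (2R,3R)-oxirane, in the same sense as for other 3,3-disubstituted allylic alcohols; this sets C-3 of the target and the precursor of C-3a.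

Step 8
Reactants: 10 the epoxy alcohol of step 7
Product: 11 (2S,3R)-3-{(2S,3E,5E)-2-[(tert-butyldimethylsilyl)oxy]-3-methylhepta-3,5-dien-1-yl}-3-(propan-2-yl)oxirane-2-carbaldehyde
Conditions: Dess–Martin periodinane, NaHCO3, CH2Cl2, 0 °C
Reagents that add atoms: none
Why: Dess–Martin oxidation under buffered conditions should give the epoxy aldehyde without touching the oxirane or the diene.

Step 9
Reactants: 11 the epoxy aldehyde of step 8
Product: 12 1-[(2R,3R)-3-{(2S,3E,5E)-2-[(tert-butyldimethylsilyl)oxy]-3-methylhepta-3,5-dien-1-yl}-3-(propan-2-yl)oxiran-2-yl]ethan-1-ol (both carbinol epimers)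
Conditions: MeMgBr, THF, −78 °C
Reagents that add atoms: methylmagnesium bromide, C[Mg]Br
Why: Grignard addition to the aldehyde at low temperature should leave the oxirane intact; the new carbinol centre is of no consequence because it is oxidised in step 10.

Step 10
Reactants: 12 the secondary alcohol of step 9
Product: 13 1-[(2S,3R)-3-{(2S,3E,5E)-2-[(tert-butyldimethylsilyl)oxy]-3-methylhepta-3,5-dien-1-yl}-3-(propan-2-yl)oxiran-2-yl]ethan-1-one
Conditions: Dess–Martin periodinane, NaHCO3, CH2Cl2, 0 °C → rt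
Reagents that add atoms: none
Why: Dess–Martin oxidation of the secondary alcohol should give the α,β-epoxy methyl ketone.

Step 11
Reactants: 13 the epoxy ketone of step 10
Product: 14 (2S,3R)-3-{(2S,3E,5E)-2-[(tert-butyldimethylsilyl)oxy]-3-methylhepta-3,5-dien-1-yl}-3-(propan-2-yl)-2-{1-[(triethylsilyl)oxy]ethenyl}oxirane
Conditions: LiN(SiMe3)2, Et3SiCl, THF, −78 °C
Reagents that add atoms: chlorotriethylsilane, CC[Si](Cl)(CC)CC
Why: Kinetic deprotonation occurs at the methyl group (the oxiranyl C–H is not acidic) and O-silylation of the enolate should give the 2-silyloxyvinyl oxirane.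

Step 12
Reactants: 14 the epoxy enol silane of step 11
Product: 16 (1S,3R,3aR,6S,8aS)-1-[(tert-butyldimethylsilyl)oxy]-3-hydroxy-6,8a-dimethyl-3-(propan-2-yl)-2,3,3a,5,6,8a-hexahydroazulen-4(1H)-one (cis-fused), via triethylsilyl ether cycloadduct 15 (not isolated)
Conditions: Et3SiOTf (10 mol %), CH2Cl2, −78 °C; then HF·pyridine, pyridine, THF, 0 °C
Reagents that add atoms: none
Why: Silylation of the oxirane oxygen by Et3SiOTf lets the C–O bond at the oxirane carbon next to the enol ether ionise with π-assistance to a 2-(triethylsilyloxy)allyl cation, which is captured across the termini of the tethered (E,E)-diene in an intramolecular (4+3) cycloaddition; the resulting silyloxocarbenium ion passes its silyl group to the next oxirane, so the triflate is a true catalyst and the tertiary oxygen ends as the silyl ether that the second stage cleaves. The closest known reaction type is the silyl triflate-catalysed (4+3) cycloaddition of epoxy enol silanes with dienes, tethered ones included. The cyclopentane closes 5-exo with respect to the diene, by attack of its disubstituted terminus on the former oxirane CH (both oxirane carbons end in the new ring), and the cycloheptenone closes as the 4π + 2π (three-carbon) ring when the enol ether CH2 bonds to the propenyl terminus in the same suprafacial event. C-3 keeps the configuration of the Sharpless epoxide because its C–O bond is never broken; C-3a forms with inversion (the diene enters anti to the leaving oxygen, which also places the isopropyl group trans to the new ring bond); C-8a comes from the compact, boat-like transition state of the W-shaped cation with the tether on the outside of the diene, which gives the cis ring fusion; C-6 follows from the (E)-propenyl terminus and is erased in step 14. The step needs ionisation at the secondary, enol ether-activated oxirane carbon and not at the tertiary one, (4+3) and not (3+2) closure, and one diene face; the alignment of the breaking C–O bond with the enol ether π system, the s-cis-capable (E,E)-diene, the three-atom tether and −78 °C are what should secure these.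

Step 13
Reactants: 16 the hydroxy ketone of step 12
Product: 17 (1S,3R,3aS,4S,6S,8aS)-1-[(tert-butyldimethylsilyl)oxy]-6,8a-dimethyl-3-(propan-2-yl)-1,2,3,3a,4,5,6,8a-octahydroazulene-3,4-diol
Conditions: Me4NBH(OAc)3, MeCN/AcOH, −30 °C
Reagents that add atoms: none
Why: Evans–Saksena hydroxyl-directed reduction, in which the C-3 alkoxy(acetoxy)borohydride delivers hydride intramolecularly to the C-4 ketone from the side of the C-3 oxygen, should give the 1,3-anti diol, i.e. the (4S) carbinol.

Step 14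
Reactants: 17 the diol of step 13
Product: 20 (1S,3R,3aS,4S,8aS)-1-[(tert-butyldimethylsilyl)oxy]-3-hydroxy-6,8a-dimethyl-8-oxo-3-(propan-2-yl)-1,2,3,3a,4,5,8,8a-octahydroazulen-4-yl (2E)-2-methylbut-2-enoate, via allylic hydroperoxide 18 (not isolated), via peroxy tiglate 19 (not isolated)
Conditions: O2, tetraphenylporphyrin (cat.), hν, CH2Cl2, 0 °C; then tigloyl chloride, pyridine, DMAP, 0 °C → rt
Reagents that add atoms: dioxygen, O=O; tigloyl chloride, C/C=C(\C)C(Cl)=O
Why: Schenck ene reaction of singlet oxygen at the only alkene, with abstraction of the single allylic hydrogen (C-6–H), should place OOH at C-8 and shift the double bond to C-6/C-7, after which acylation of the hydroperoxide and Kornblum–DeLaMare-type elimination of tiglic acid give the enone while the same acid chloride esterifies the C-4 hydroxyl (the tertiary C-3 hydroxyl is too hindered); no stereocentre is created.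

Step 15
Reactants: 20 the enone tiglate of step 14
Product: 21 (1S,3R,3aS,4S,8S,8aR)-1-[(tert-butyldimethylsilyl)oxy]-3,8-dihydroxy-6,8a-dimethyl-3-(propan-2-yl)-1,2,3,3a,4,5,8,8a-octahydroazulen-4-yl (2E)-2-methylbut-2-enoate (8-OH trans to the 8a-methyl group)
Conditions: NaBH4, CeCl3·7H2O, MeOH, −78 °C
Reagents that add atoms: none
Why: Luche 1,2-reduction, in which hydride should enter from the convex face on the side of the angular methyl group and away from the silyloxy-bearing C-1 branch of the quaternary carbon, to give the (8S) alcohol.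

Step 16
Reactants: 21 the allylic alcohol of step 15
Product: 22 (1S,3R,3aS,4S,6S,7R,8R,8aR)-1-[(tert-butyldimethylsilyl)oxy]-6,7-epoxy-3,8-dihydroxy-6,8a-dimethyl-3-(propan-2-yl)decahydroazulen-4-yl (2E)-2-methylbut-2-enoate (oxirane cis to 8-OH)
Conditions: VO(acac)2 (5 mol %), t-BuOOH, CH2Cl2, 0 °C → rt
Reagents that add atoms: tert-butyl hydroperoxide, CC(C)(C)OO
Why: Vanadium-catalysed hydroxyl-directed epoxidation of the cyclic allylic alcohol should deliver oxygen syn to the C-8 hydroxyl, which sets C-6 and C-7, while the electron-poor tiglate alkene is inert.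

Step 17
Reactants: 22 the epoxy alcohol of step 16
Product: 23 (1S,3R,3aS,4S,6S,7R,8R,8aR)-1-[(tert-butyldimethylsilyl)oxy]-6,7-epoxy-3-hydroxy-6,8a-dimethyl-3-(propan-2-yl)decahydroazulene-4,8-diyl bis[(2E)-2-methylbut-2-enoate]
Conditions: tigloyl chloride, pyridine, DMAP, CH2Cl2, 0 °C → rt
Reagents that add atoms: tigloyl chloride, C/C=C(\C)C(Cl)=O
Why: DMAP-catalysed acylation of the one remaining secondary alcohol should proceed with retention, since the tertiary alcohol is too hindered to react and the silyl ether masks the C-1 hydroxyl.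

Step 18
Reactants: 23 the bis-tiglate silyl ether of step 17
Product: 24 (1S,3R,3aS,4S,6S,7R,8R,8aS)-6,7-epoxy-1,3-dihydroxy-6,8a-dimethyl-3-(propan-2-yl)decahydroazulene-4,8-diyl bis[(2E)-2-methylbut-2-enoate] (CNP0265715.1)
Conditions: HF·pyridine, pyridine, THF, 0 °C → rt
Reagents that add atoms: none
Why: Fluoride-mediated cleavage of the silyl ether under buffered, non-basic conditions should spare the epoxide and the esters and avoid acyl migration.

**Compound list**

1 | (E)-but-2-enal (crotonaldehyde) | C/C=C/C=O | starting material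
2 | 2-(triphenylphosphoranylidene)propanal | CC(C=O)=P(c1ccccc1)(c1ccccc1)c1ccccc1 | starting material
3 | (2E,4E)-2-methylhexa-2,4-dienal | O=C/C(C)=C/C=C/C | intermediate
4 | allenylboronic acid pinacol ester [4,4,5,5-tetramethyl-2-(propa-1,2-dien-1-yl)-1,3,2-dioxaborolane] | C=C=CB1OC(C)(C)C(C)(C)O1 | starting material
5 | (4S,5E,7E)-5-methylnona-5,7-dien-1-yn-4-ol | C#CC[C@H](O)/C(C)=C/C=C/C | intermediate
6 | tert-butyldimethyl{[(4S,5E,7E)-5-methylnona-5,7-dien-1-yn-4-yl]oxy}silane | C#CC[C@H](O[Si](C)(C)C(C)(C)C)/C(C)=C/C=C/C | intermediate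
7 | methyl (5S,6E,8E)-5-[(tert-butyldimethylsilyl)oxy]-6-methyldeca-6,8-dien-2-ynoate | COC(=O)C#CC[C@H](O[Si](C)(C)C(C)(C)C)/C(C)=C/C=C/C | intermediate
8 | methyl (2E,5S,6E,8E)-5-[(tert-butyldimethylsilyl)oxy]-6-methyl-3-(propan-2-yl)deca-2,6,8-trienoate | COC(=O)/C=C(/C(C)C)C[C@H](O[Si](C)(C)C(C)(C)C)/C(C)=C/C=C/C | intermediate
9 | (2E,5S,6E,8E)-5-[(tert-butyldimethylsilyl)oxy]-6-methyl-3-(propan-2-yl)deca-2,6,8-trien-1-ol | OC/C=C(/C(C)C)C[C@H](O[Si](C)(C)C(C)(C)C)/C(C)=C/C=C/C | intermediate
10 | [(2R,3R)-3-{(2S,3E,5E)-2-[(tert-butyldimethylsilyl)oxy]-3-methylhepta-3,5-dien-1-yl}-3-(propan-2-yl)oxiran-2-yl]methanol | OC[C@H]1O[C@@]1(C(C)C)C[C@H](O[Si](C)(C)C(C)(C)C)/C(C)=C/C=C/C | intermediate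
11 | (2S,3R)-3-{(2S,3E,5E)-2-[(tert-butyldimethylsilyl)oxy]-3-methylhepta-3,5-dien-1-yl}-3-(propan-2-yl)oxirane-2-carbaldehyde | O=C[C@H]1O[C@@]1(C(C)C)C[C@H](O[Si](C)(C)C(C)(C)C)/C(C)=C/C=C/C | intermediate
12 | 1-[(2R,3R)-3-{(2S,3E,5E)-2-[(tert-butyldimethylsilyl)oxy]-3-methylhepta-3,5-dien-1-yl}-3-(propan-2-yl)oxiran-2-yl]ethan-1-ol (both carbinol epimers) | CC(O)[C@H]1O[C@@]1(C(C)C)C[C@H](O[Si](C)(C)C(C)(C)C)/C(C)=C/C=C/C | intermediate
13 | 1-[(2S,3R)-3-{(2S,3E,5E)-2-[(tert-butyldimethylsilyl)oxy]-3-methylhepta-3,5-dien-1-yl}-3-(propan-2-yl)oxiran-2-yl]ethan-1-one | CC(=O)[C@H]1O[C@@]1(C(C)C)C[C@H](O[Si](C)(C)C(C)(C)C)/C(C)=C/C=C/C | intermediate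
14 | (2S,3R)-3-{(2S,3E,5E)-2-[(tert-butyldimethylsilyl)oxy]-3-methylhepta-3,5-dien-1-yl}-3-(propan-2-yl)-2-{1-[(triethylsilyl)oxy]ethenyl}oxirane | C=C(O[Si](CC)(CC)CC)[C@H]1O[C@@]1(C(C)C)C[C@H](O[Si](C)(C)C(C)(C)C)/C(C)=C/C=C/C | intermediate
15 | (1S,3R,3aR,6S,8aS)-1-[(tert-butyldimethylsilyl)oxy]-6,8a-dimethyl-3-(propan-2-yl)-3-[(triethylsilyl)oxy]-2,3,3a,5,6,8a-hexahydroazulen-4(1H)-one | O=C1C[C@H](C)C=C[C@@]2(C)[C@@H]1[C@](O[Si](CC)(CC)CC)(C(C)C)C[C@@H]2O[Si](C)(C)C(C)(C)C | intermediate
16 | (1S,3R,3aR,6S,8aS)-1-[(tert-butyldimethylsilyl)oxy]-3-hydroxy-6,8a-dimethyl-3-(propan-2-yl)-2,3,3a,5,6,8a-hexahydroazulen-4(1H)-one | O=C1C[C@H](C)C=C[C@@]2(C)[C@@H]1[C@](O)(C(C)C)C[C@@H]2O[Si](C)(C)C(C)(C)C | intermediate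
17 | (1S,3R,3aS,4S,6S,8aS)-1-[(tert-butyldimethylsilyl)oxy]-6,8a-dimethyl-3-(propan-2-yl)-1,2,3,3a,4,5,6,8a-octahydroazulene-3,4-diol | O[C@H]1C[C@H](C)C=C[C@@]2(C)[C@@H]1[C@](O)(C(C)C)C[C@@H]2O[Si](C)(C)C(C)(C)C | intermediate
18 | C-8 allylic hydroperoxide of 17 with the alkene at C-6/C-7 (OOH on the face of the 8a-methyl group) | O[C@H]1CC(C)=C[C@@H](OO)[C@@]2(C)[C@@H]1[C@](O)(C(C)C)C[C@@H]2O[Si](C)(C)C(C)(C)C | intermediate
19 | C-4 tiglate and C-8 peroxy tiglate of 18 | C/C=C(\C)C(=O)O[C@H]1CC(C)=C[C@@H](OOC(=O)/C(C)=C/C)[C@@]2(C)[C@@H]1[C@](O)(C(C)C)C[C@@H]2O[Si](C)(C)C(C)(C)C | intermediate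
20 | (1S,3R,3aS,4S,8aS)-1-[(tert-butyldimethylsilyl)oxy]-3-hydroxy-6,8a-dimethyl-8-oxo-3-(propan-2-yl)-1,2,3,3a,4,5,8,8a-octahydroazulen-4-yl (2E)-2-methylbut-2-enoate | C/C=C(\C)C(=O)O[C@H]1CC(C)=CC(=O)[C@@]2(C)[C@@H]1[C@](O)(C(C)C)C[C@@H]2O[Si](C)(C)C(C)(C)C | intermediate
21 | (1S,3R,3aS,4S,8S,8aR)-1-[(tert-butyldimethylsilyl)oxy]-3,8-dihydroxy-6,8a-dimethyl-3-(propan-2-yl)-1,2,3,3a,4,5,8,8a-octahydroazulen-4-yl (2E)-2-methylbut-2-enoate | C/C=C(\C)C(=O)O[C@H]1CC(C)=C[C@H](O)[C@@]2(C)[C@@H]1[C@](O)(C(C)C)C[C@@H]2O[Si](C)(C)C(C)(C)C | intermediate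
22 | (1S,3R,3aS,4S,6S,7R,8R,8aR)-1-[(tert-butyldimethylsilyl)oxy]-6,7-epoxy-3,8-dihydroxy-6,8a-dimethyl-3-(propan-2-yl)decahydroazulen-4-yl (2E)-2-methylbut-2-enoate | C/C=C(\C)C(=O)O[C@H]1C[C@]2(C)O[C@@H]2[C@H](O)[C@@]2(C)[C@@H]1[C@](O)(C(C)C)C[C@@H]2O[Si](C)(C)C(C)(C)C | intermediate
23 | (1S,3R,3aS,4S,6S,7R,8R,8aR)-1-[(tert-butyldimethylsilyl)oxy]-6,7-epoxy-3-hydroxy-6,8a-dimethyl-3-(propan-2-yl)decahydroazulene-4,8-diyl bis[(2E)-2-methylbut-2-enoate] | C/C=C(\C)C(=O)O[C@H]1C[C@]2(C)O[C@@H]2[C@H](OC(=O)/C(C)=C/C)[C@@]2(C)[C@@H]1[C@](O)(C(C)C)C[C@@H]2O[Si](C)(C)C(C)(C)C | intermediate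
24 | (1S,3R,3aS,4S,6S,7R,8R,8aS)-6,7-epoxy-1,3-dihydroxy-6,8a-dimethyl-3-(propan-2-yl)decahydroazulene-4,8-diyl bis[(2E)-2-methylbut-2-enoate] | C/C=C(\C)C(=O)O[C@H]1C[C@]2(C)O[C@@H]2[C@H](OC(=O)/C(C)=C/C)[C@@]2(C)[C@@H]1[C@](O)(C(C)C)C[C@@H]2O | target

**Step count and risks**

Total steps: 18. Longest linear sequence: 18 steps (from crotonaldehyde 1).

Steps most likely to fail:

Step 12. The oxirane may ionise at its tertiary carbon with hydride shift instead of at the enol ether-activated carbon, the cation may close (3+2) instead of (4+3), or the diene face may be poorly controlled. The fallback keeps the cycloaddition but changes the cation precursor and the way it is generated. It sets out from 13: SmI2 in THF/MeOH at −90 °C cleaves the α C–O bond to give (4S,6S,7E,9E)-6-[(tert-butyldimethylsilyl)oxy]-4-hydroxy-7-methyl-4-(propan-2-yl)undeca-7,9-dien-2-one F1. Et3SiOTf and 2,6-lutidine at −78 °C give the bis-silyl ether F2. The kinetic lithium enolate (LiN(iPr)2, −78 °C) is chlorinated with N-chlorosuccinimide to give the chloromethyl ketone F3. Sodium 2,2,2-trifluoroethoxide in 2,2,2-trifluoroethanol then enolises F3 toward the ring-fusion carbon and expels chloride; the free oxyallyl cation should undergo the same intramolecular (4+3) cycloaddition, the bulky isopropyl group steering the new bond. The route is rejoined at 15, which is desilylated to 16 as in step 12.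

Step 14. The ene reaction may be slow at the hindered cis-disubstituted ring alkene, or the hydroperoxide may fragment before it is acylated. The fallback sets out from 17: m-chloroperbenzoic acid should epoxidise the alkene from the convex face to give the 7,8-epoxide F4, on the face that also carries the C-6 hydrogen. Excess Et2Al(TMP) in toluene at 0 °C then effects syn β-elimination to the C-6/C-7-unsaturated 3,4,8-triol F5. MnO2 oxidises only the allylic hydroxyl to give the hydroxy enone F6, and tigloyl chloride/pyridine/DMAP esterifies C-4–OH, returning to the route at 20.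

Step 15. Hydride may attack from the concave face and give mainly the C-8 epimer. The fallback sets out from 20: the epimeric allylic alcohol F7 obtained in that event is inverted by Mitsunobu reaction with chloroacetic acid (PPh3, diisopropyl azodicarboxylate, THF) to give the (8S) chloroacetate F8. Thiourea and NaHCO3 in ethanol remove the chloroacetyl group without touching the tiglate, returning to the route at 21.

**Further compounds**

F1 | step 12 | (4S,6S,7E,9E)-6-[(tert-butyldimethylsilyl)oxy]-4-hydroxy-7-methyl-4-(propan-2-yl)undeca-7,9-dien-2-one | CC(=O)C[C@](O)(C(C)C)C[C@H](O[Si](C)(C)C(C)(C)C)/C(C)=C/C=C/C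
F2 | step 12 | (4S,6S,7E,9E)-6-[(tert-butyldimethylsilyl)oxy]-7-methyl-4-(propan-2-yl)-4-[(triethylsilyl)oxy]undeca-7,9-dien-2-one | CC(=O)C[C@](O[Si](CC)(CC)CC)(C(C)C)C[C@H](O[Si](C)(C)C(C)(C)C)/C(C)=C/C=C/C
F3 | step 12 | (4S,6S,7E,9E)-6-[(tert-butyldimethylsilyl)oxy]-1-chloro-7-methyl-4-(propan-2-yl)-4-[(triethylsilyl)oxy]undeca-7,9-dien-2-one | ClCC(=O)C[C@](O[Si](CC)(CC)CC)(C(C)C)C[C@H](O[Si](C)(C)C(C)(C)C)/C(C)=C/C=C/C
F4 | step 14 | 7,8-epoxide of diol 17 (oxirane on the face of the 8a-methyl group) | O[C@H]1C[C@H](C)[C@H]2O[C@H]2[C@@]3(C)[C@@H]1[C@](O)(C(C)C)C[C@@H]3O[Si](C)(C)C(C)(C)C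
F5 | step 14 | 1-[(tert-butyldimethylsilyl)oxy]-6,8a-dimethyl-3-(propan-2-yl)-1,2,3,3a,4,5,8,8a-octahydroazulene-3,4,8-triol (8-OH cis to the 8a-methyl group) | O[C@H]1CC(C)=C[C@@H](O)[C@@]2(C)[C@@H]1[C@](O)(C(C)C)C[C@@H]2O[Si](C)(C)C(C)(C)C
F6 | step 14 | 3-[(tert-butyldimethylsilyl)oxy]-1,8-dihydroxy-3a,6-dimethyl-1-(propan-2-yl)-2,3,3a,7,8,8a-hexahydroazulen-4(1H)-one (the C-4 alcohol corresponding to 20) | O[C@H]1CC(C)=CC(=O)[C@@]2(C)[C@@H]1[C@](O)(C(C)C)C[C@@H]2O[Si](C)(C)C(C)(C)C
F7 | step 15 | C-8 epimer of 21 (8-OH cis to the 8a-methyl group) | C/C=C(\C)C(=O)O[C@H]1CC(C)=C[C@@H](O)[C@@]2(C)[C@@H]1[C@](O)(C(C)C)C[C@@H]2O[Si](C)(C)C(C)(C)C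
F8 | step 15 | C-8 chloroacetate of 21 | C/C=C(\C)C(=O)O[C@H]1CC(C)=C[C@H](OC(=O)CCl)[C@@]2(C)[C@@H]1[C@](O)(C(C)C)C[C@@H]2O[Si](C)(C)C(C)(C)C
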